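The route rests on cutting the dihydropyranone ring of the target across C2–C3 and O1–C6, back to acetaldehyde and a 1,3-bis(silyloxy)diene carried by the finished coumarin. The key step exploits the vinylogous ester O1–C6=C5–C4=O of that ring and its acetaldehyde-derived carbinol carbon C2: a catalyst-controlled hetero-Diels–Alder reaction closes the six-membered ring, sets C2 (S), and, after acid work-up, gives the target itself. Its precursor is the per-silylated 3-acetoacetylcoumarin, assembled from a citrinin-type quinone methide (side-chain stereocentres from copper-catalysed arylation of (2R,3R)-2,3-epoxybutane) and 4-hydroxy-6-methyl-2-pyranone.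

Key step: step 8

Remark 1: the (R,R)-configured chromium salen catalyst is assumed to expose the Re face of bound acetaldehyde (the sense that gives S at C2, because CH3 ranks below the ring CH2); if the sense proves opposite, the (S,S)-complex is used instead.
Remark 2: compound 10 is written as the dehydrated quinone methide; its hydrate (the lactol, a masked salicylaldehyde) would react in the same way in step 6.

Step 1
Reactants: 1 1-bromo-3,5-dimethoxybenzene; 2 (2R,3R)-2,3-dimethyloxirane
Product: 4 (2R,3R)-3-(3,5-dimethoxyphenyl)butan-2-ol, via 3,5-dimethoxyphenylmagnesium bromide 3 (not isolated)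
Conditions: Mg, I2 (cat.), THF, reflux; then CuI (10 mol %), 2, THF, −30 to 0 °C; aq. NH4Cl
Reagents that add atoms: none
Why: Copper-catalysed Grignard opening of the C2-symmetric trans-epoxide is an SN2 process with inversion at the attacked carbon, so it should give the erythro (2R,3R) alcohol, and the two epoxide carbons are equivalent so no regiochemical question arises.

Step 2
Reactants: 4 (2R,3R)-3-(3,5-dimethoxyphenyl)butan-2-ol
Product: 6 (2R,3R)-3-(3,5-dimethoxy-4-methylphenyl)butan-2-ol, via dilithiated aryl alkoxide 5 (not isolated)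
Conditions: n-BuLi (2.3 equiv), THF, 0 °C to rt; MeI, −78 to 0 °C; then H2O
Reagents that add atoms: iodomethane, CI
Why: Directed ortho-metalation: after alkoxide formation the second equivalent of n-BuLi should remove the proton flanked by both methoxy groups, and the aryllithium is C-methylated while the lithium alkoxide stays inert to MeI at low temperature.

Step 3
Reactants: 6 (2R,3R)-3-(3,5-dimethoxy-4-methylphenyl)butan-2-ol
Product: 8 (2R,3R)-3-(3,5-dimethoxy-2,4-dimethylphenyl)butan-2-ol, via (3R,4R)-6,8-dimethoxy-3,4,7-trimethylisochromane 7 (not isolated)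
Conditions: (CH2O)n (1.0 equiv), TFA, CH2Cl2, 0 °C to rt; then Et3SiH (3 equiv), rt; aq. NaHCO3/MeOH
Reagents that add atoms: formaldehyde (as paraformaldehyde), C=O
Why: Oxa-Pictet–Spengler cyclisation at the ring position ortho to the side chain and para to a methoxy group, followed by ionic hydrogenation (acidolysis of the 2,4-dimethoxybenzyl-type C1–O bond and hydride transfer from Et3SiH), should leave the one-carbon unit as an aryl methyl group and return the free alcohol with both stereocentres untouched.

Step 4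
Reactants: 8 (2R,3R)-3-(3,5-dimethoxy-2,4-dimethylphenyl)butan-2-ol
Product: 9 5-[(2R,3R)-3-hydroxybutan-2-yl]-2,4-dimethylbenzene-1,3-diol
Conditions: BBr3 (4 equiv), CH2Cl2, −78 °C to rt; then H2O
Reagents that add atoms: none
Why: Lewis-acid cleavage of both aryl methyl ethers (bromide attacks the methyl groups in an SN2 fashion) should give the resorcinol, the secondary alkyl borate being hydrolysed on work-up without touching the stereocentres.

Step 5
Reactants: 9 5-[(2R,3R)-3-hydroxybutan-2-yl]-2,4-dimethylbenzene-1,3-diol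
Product: 10 (3R,4R)-8-hydroxy-3,4,5,7-tetramethyl-3,4-dihydro-6H-isochromen-6-one
Conditions: HC(OEt)3 (5 equiv), TFA, 0 °C to rt; aqueous work-up
Reagents that add atoms: triethyl orthoformate, CCOC(OCC)OCC
Why: Orthoformate formylation (electrophilic aromatic substitution by the dialkoxycarbenium ion) at the only free ring position, ortho and para to the two hydroxyls, then capture by the side-chain hydroxyl and loss of ethanol, should give the citrinin-type para-quinone methide, in which aldehyde and alcohol mask each other.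

Step 6
Reactants: 10 (3R,4R)-8-hydroxy-3,4,5,7-tetramethyl-3,4-dihydro-6H-isochromen-6-one; 11 4-hydroxy-6-methyl-2H-pyran-2-one
Product: 13 7-hydroxy-5-[(2R,3R)-3-hydroxybutan-2-yl]-6,8-dimethyl-3-(3-oxobutanoyl)-2H-chromen-2-one, via isochromanyl pyranone adduct 12 (not isolated)
Conditions: piperidine (20 mol %), EtOH, reflux; then dilute AcOH
Reagents that add atoms: none
Why: A Knoevenagel-type coumarin synthesis on the masked salicylaldehyde: 1,6-addition of C3 of the pyranone to C1 of the quinone methide, lactone exchange by the neighbouring phenol (which opens the pyranone to the acetoacetyl chain) and E1cB opening of the isochromane ring should give the conjugated coumarin and free the side-chain alcohol.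

Step 7
Reactants: 13 7-hydroxy-5-[(2R,3R)-3-hydroxybutan-2-yl]-6,8-dimethyl-3-(3-oxobutanoyl)-2H-chromen-2-one
Product: 14 3-[(1Z)-1,3-bis(trimethylsilyloxy)buta-1,3-dien-1-yl]-6,8-dimethyl-7-(trimethylsilyloxy)-5-[(2R,3R)-3-(trimethylsilyloxy)butan-2-yl]-2H-chromen-2-one
Conditions: TMSOTf (4.5 equiv), Et3N (6 equiv), Et2O, 0 °C to rt; pentane, filtration under argon (crude, used at once)
Reagents that add atoms: trimethylsilyl trifluoromethanesulfonate, C[Si](C)(C)OS(=O)(=O)C(F)(F)F
Why: Soft enolisation and silylation: TMSOTf/Et3N should silylate the phenol, the alcohol and the enol and then convert the remaining methyl ketone (or its vinylogous methyl) into the cross-conjugated bis(silyl enol ether), both mono-silyl regioisomers converging on the same diene.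

Step 8
Reactants: 14 3-[(1Z)-1,3-bis(trimethylsilyloxy)buta-1,3-dien-1-yl]-6,8-dimethyl-7-(trimethylsilyloxy)-5-[(2R,3R)-3-(trimethylsilyloxy)butan-2-yl]-2H-chromen-2-one; 15 acetaldehyde
Product: 17 7-hydroxy-5-[(2R,3R)-3-hydroxybutan-2-yl]-6,8-dimethyl-3-[(2S)-2-methyl-4-oxo-3,4-dihydro-2H-pyran-6-yl]-2H-chromen-2-one, via bis(silyloxy)dihydropyran cycloadduct 16 (not isolated)
Conditions: 15 (5 equiv), (R,R)-[Cr(salen)]BF4 (5 mol %; salen = N,N′-bis(3,5-di-tert-butylsalicylidene)cyclohexane-1,2-diaminate), 4 Å MS, t-BuOMe, −30 °C; then TFA, CH2Cl2/H2O, 0 °C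
Reagents that add atoms: none
Why: Catalytic enantioselective hetero-Diels–Alder reaction of a 1,3-dioxygenated diene with an aldehyde: acetaldehyde binds to the cationic trivalent chromium centre, the CH2 terminus of the diene bonds to its carbonyl carbon and the carbonyl oxygen bonds to the silyloxy- and aryl-bearing diene carbon in one concerted, asynchronous [4+2] event in which the C–C bond leads. The dihydropyran ring is thus closed by cycloaddition (C3–C2 and O1–C6 formed together), after which TFA expels Me3SiOH from the ketal carbon C6, unmasks the C4 ketone to give the vinylogous ester and removes the two remaining TMS ethers. The only new stereocentre, C2, is set by the chiral salen ligand, which should expose the Re face of the bound aldehyde, and the remote (R,R) side chain is not expected to interfere. Regioselectivity is secured by the 3-silyloxy group, which makes the unsubstituted CH2 terminus the nucleophilic end, and chemoselectivity over the coumarin C4 acceptor by the much higher electrophilicity of the coordinated aldehyde, used in excess. The configuration at the ketal carbon C6 and the geometry of the diene are without consequence because C6 becomes sp2. The closest known reaction type is the chromium–salen-catalysed cycloaddition of 1-alkoxy-3-silyloxybutadienes with aliphatic aldehydes followed by acid-induced elimination to 2-substituted 2,3-dihydro-4H-pyran-4-ones.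

Compound list
1 | 1-bromo-3,5-dimethoxybenzene | COc1cc(Br)cc(OC)c1 | starting material
2 | (2R,3R)-2,3-dimethyloxirane (trans-2,3-epoxybutane) | C[C@H]1O[C@@H]1C | starting material
3 | 3,5-dimethoxyphenylmagnesium bromide | COc1cc([Mg]Br)cc(OC)c1 | intermediate
4 | (2R,3R)-3-(3,5-dimethoxyphenyl)butan-2-ol | COc1cc([C@@H](C)[C@@H](C)O)cc(OC)c1 | intermediate
5 | lithium (2R,3R)-3-(4-lithio-3,5-dimethoxyphenyl)butan-2-olate | COc1cc([C@@H](C)[C@@H](C)O[Li])cc(OC)c1[Li] | intermediate
6 | (2R,3R)-3-(3,5-dimethoxy-4-methylphenyl)butan-2-ol | COc1cc([C@@H](C)[C@@H](C)O)cc(OC)c1C | intermediate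
7 | (3R,4R)-6,8-dimethoxy-3,4,7-trimethylisochromane | COc1cc2[C@@H](C)[C@@H](C)OCc2c(OC)c1C | intermediate
8 | (2R,3R)-3-(3,5-dimethoxy-2,4-dimethylphenyl)butan-2-ol | COc1cc([C@@H](C)[C@@H](C)O)c(C)c(OC)c1C | intermediate
9 | 5-[(2R,3R)-3-hydroxybutan-2-yl]-2,4-dimethylbenzene-1,3-diol | Oc1cc([C@@H](C)[C@@H](C)O)c(C)c(O)c1C | intermediate
10 | (3R,4R)-8-hydroxy-3,4,5,7-tetramethyl-3,4-dihydro-6H-isochromen-6-one | CC1=C2[C@@H](C)[C@@H](C)OC=C2C(O)=C(C)C1=O | intermediate
11 | 4-hydroxy-6-methyl-2H-pyran-2-one | Cc1cc(O)cc(=O)o1 | starting material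
12 | 3-[(3R,4R)-6,8-dihydroxy-3,4,5,7-tetramethylisochroman-1-yl]-4-hydroxy-6-methyl-2H-pyran-2-one (C1 epimers) | Cc1c(O)c(C)c2[C@@H](C)[C@@H](C)OC(c3c(O)cc(C)oc3=O)c2c1O | intermediate
13 | 7-hydroxy-5-[(2R,3R)-3-hydroxybutan-2-yl]-6,8-dimethyl-3-(3-oxobutanoyl)-2H-chromen-2-one | CC(=O)CC(=O)c1cc2c([C@@H](C)[C@@H](C)O)c(C)c(O)c(C)c2oc1=O | intermediate
14 | 3-[(1Z)-1,3-bis(trimethylsilyloxy)buta-1,3-dien-1-yl]-6,8-dimethyl-7-(trimethylsilyloxy)-5-[(2R,3R)-3-(trimethylsilyloxy)butan-2-yl]-2H-chromen-2-one | C=C(O[Si](C)(C)C)/C=C(\O[Si](C)(C)C)c1cc2c([C@@H](C)[C@@H](C)O[Si](C)(C)C)c(C)c(O[Si](C)(C)C)c(C)c2oc1=O | intermediate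
15 | acetaldehyde | CC=O | starting material
16 | 3-[(2S)-2-methyl-4,6-bis(trimethylsilyloxy)-3,6-dihydro-2H-pyran-6-yl]-6,8-dimethyl-7-(trimethylsilyloxy)-5-[(2R,3R)-3-(trimethylsilyloxy)butan-2-yl]-2H-chromen-2-one (C6 of the pyran undefined) | C[C@H]1CC(O[Si](C)(C)C)=CC(O[Si](C)(C)C)(O1)c1cc2c([C@@H](C)[C@@H](C)O[Si](C)(C)C)c(C)c(O[Si](C)(C)C)c(C)c2oc1=O | intermediate
17 | 7-hydroxy-5-[(2R,3R)-3-hydroxybutan-2-yl]-6,8-dimethyl-3-[(2S)-2-methyl-4-oxo-3,4-dihydro-2H-pyran-6-yl]-2H-chromen-2-one | Cc1c(O)c(C)c2oc(=O)c(C3=CC(=O)C[C@H](C)O3)cc2c1[C@@H](C)[C@@H](C)O | target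

Total step count: 8. Longest linear sequence: 8 steps (from 1; compounds 2, 11 and 15 are purchased).

Steps most likely to fail

Step 8. Facial discrimination at the small aldehyde may be poor with this 1,1-disubstituted diene terminus. The catalyst may also work through an open aldol manifold or turn over slowly, so that acetaldehyde self-condenses or the diene is lost by protodesilylation. The fallback sets out from 10 and comes back at 17; it buys the C2 centre instead of making it. Methyl (S)-3-hydroxybutanoate is silylated (TBSCl, imidazole, DMF) to methyl (S)-3-[(tert-butyldimethylsilyl)oxy]butanoate F1. The dianion of methyl acetoacetate (NaH, then n-BuLi, THF, 0 °C) is acylated with F1 to methyl (7S)-7-[(tert-butyldimethylsilyl)oxy]-3,5-dioxooctanoate F2. DBU in toluene at 80 °C should close F2 to (S)-6-{2-[(tert-butyldimethylsilyl)oxy]propyl}-4-hydroxy-2H-pyran-2-one F3. F3 is condensed with quinone methide 10 under the conditions of step 6 to 3-{(5S)-5-[(tert-butyldimethylsilyl)oxy]-3-oxohexanoyl}-7-hydroxy-5-[(2R,3R)-3-hydroxybutan-2-yl]-6,8-dimethyl-2H-chromen-2-one F4. TFA in CH2Cl2 then removes the silyl group and cyclodehydrates the δ-hydroxy-β-diketone (addition of the hydroxyl to the aryl ketone, loss of water) to 17. The C–O bond at the stereocentre is never broken, so S is retained.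

Step 6. The sequence may halt at the C1 adduct 12 if lactone exchange by the hindered phenol is slow, or the isochromane ring may fail to open. The fallback sets out from 8 and comes back at 13; it blocks the hydroxyl so that no isochromane can form and runs a classical Knoevenagel condensation on an open salicylaldehyde. Alcohol 8 is acetylated (Ac2O, pyridine, DMAP) to (2R,3R)-3-(3,5-dimethoxy-2,4-dimethylphenyl)butan-2-yl acetate F5. Rieche formylation (Cl2CHOMe, TiCl4, CH2Cl2, −78 to 0 °C) at the last free ring position should give (2R,3R)-3-(2-formyl-3,5-dimethoxy-4,6-dimethylphenyl)butan-2-yl acetate F6. BBr3 (CH2Cl2, −78 to 0 °C) cleaves both methyl ethers to (2R,3R)-3-(2-formyl-3,5-dihydroxy-4,6-dimethylphenyl)butan-2-yl acetate F7. Condensation with 11 (piperidine, EtOH, reflux) gives (2R,3R)-3-[7-hydroxy-6,8-dimethyl-2-oxo-3-(3-oxobutanoyl)-2H-chromen-5-yl]butan-2-yl acetate F8. Methanolysis (K2CO3, MeOH, rt, then acidification) returns 13.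

Step 3. A second formaldehyde unit may enter the remaining ring position once 8 has formed (over-alkylation), or the benzylic cation may be captured by another arene instead of by hydride. The fallback sets out from 6 and comes back at 8; it replaces electrophilic alkylation by halogen–metal exchange. NBS (MeCN, 0 °C) should brominate para to a methoxy group to give (2R,3R)-3-(2-bromo-3,5-dimethoxy-4-methylphenyl)butan-2-ol F9. n-BuLi (2.2 equiv, THF, −78 °C) followed by MeI then gives 8.

Further compounds
F1 | step 8 | methyl (S)-3-[(tert-butyldimethylsilyl)oxy]butanoate | C[C@@H](CC(=O)OC)O[Si](C)(C)C(C)(C)C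
F2 | step 8 | methyl (7S)-7-[(tert-butyldimethylsilyl)oxy]-3,5-dioxooctanoate | C[C@@H](CC(=O)CC(=O)CC(=O)OC)O[Si](C)(C)C(C)(C)C
F3 | step 8 | (S)-6-{2-[(tert-butyldimethylsilyl)oxy]propyl}-4-hydroxy-2H-pyran-2-one | C[C@@H](Cc1cc(O)cc(=O)o1)O[Si](C)(C)C(C)(C)C
F4 | step 8 | 3-{(5S)-5-[(tert-butyldimethylsilyl)oxy]-3-oxohexanoyl}-7-hydroxy-5-[(2R,3R)-3-hydroxybutan-2-yl]-6,8-dimethyl-2H-chromen-2-one | C[C@@H](CC(=O)CC(=O)c1cc2c([C@@H](C)[C@@H](C)O)c(C)c(O)c(C)c2oc1=O)O[Si](C)(C)C(C)(C)C
F5 | step 6 | (2R,3R)-3-(3,5-dimethoxy-2,4-dimethylphenyl)butan-2-yl acetate | COc1cc([C@@H](C)[C@@H](C)OC(C)=O)c(C)c(OC)c1C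
F6 | step 6 | (2R,3R)-3-(2-formyl-3,5-dimethoxy-4,6-dimethylphenyl)butan-2-yl acetate | COc1c(C=O)c([C@@H](C)[C@@H](C)OC(C)=O)c(C)c(OC)c1C
F7 | step 6 | (2R,3R)-3-(2-formyl-3,5-dihydroxy-4,6-dimethylphenyl)butan-2-yl acetate | Oc1c(C=O)c([C@@H](C)[C@@H](C)OC(C)=O)c(C)c(O)c1C
F8 | step 6 | (2R,3R)-3-[7-hydroxy-6,8-dimethyl-2-oxo-3-(3-oxobutanoyl)-2H-chromen-5-yl]butan-2-yl acetate | CC(=O)CC(=O)c1cc2c([C@@H](C)[C@@H](C)OC(C)=O)c(C)c(O)c(C)c2oc1=O
F9 | step 3 | (2R,3R)-3-(2-bromo-3,5-dimethoxy-4-methylphenyl)butan-2-ol | COc1cc([C@@H](C)[C@@H](C)O)c(Br)c(OC)c1C
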